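The easy step comes first: I set target against catalyst. In the violet run the first reading, 40 mM at 5.4 min, is 13.3 times the catalyst charged.

common to all: catalyst 3.00 mM
- violet: substrate 300 mM; reagent 360 mM
- red: substrate 120 mM; reagent 180 mM
- amber: substrate 150 mM; reagent 360 mM
- green: substrate 300 mM; reagent 720 mM
- blue: substrate 750 mM; reagent 900 mM; time 38 min

| violet run: time / min | violet run: [target] / mM | red run: time / min | red run: [target] / mM | amber run: time / min | amber run: [target] / mM | green run: time / min | green run: [target] / mM |
|---|---|---|---|---|---|---|---|
| 5.4 | 40 | 5.4 | 8 | 5.4 | 19 | 5.4 | 64 |
| 11 | 73 | 11 | 19 | 11 | 45 | 11 | 126 |
| 16 | 95 | 16 | 28 | 16 | 52 | 16 | 149 |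
| 22 | 123 | 22 | 36 | 22 | 64 | 22 | 188 |
| 27 | 138 | 27 | 39 | 27 | 73 | 27 | 203 |
| 33 | 147 | 33 | 49 | 33 | 85 | 33 | 223 |
| 38 | 169 | 38 | 50 | 38 | 94 | 38 | 235 |

(each reading ± 3 mM)

- Overall: substrate + reagent -> target, with catalyst as catalyst.
- Constant volume, constant temperature.
- Bound and free are read together.
- "The second partner" is reagent.
- An order is taken over about fifteen percent of the charge, up and down.

- how the opening rate goes with [reagent] round the charge of the violet run: the exponent of the rate at two percent of substrate gone to target
- how the opening rate goes with [substrate] round the charge of the violet run: the exponent of the rate at two percent of substrate gone to target (one fixed amount of target, the same in the runs compared)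
- the red run starts with 180 mM less of substrate and of reagent than the violet run, and with no target. Compared where both hold the same amount of substrate, once fifteen percent of what the red run was charged with has turned into target, is the red run faster, slower or alike (within a tenth)?
- target in the blue run at 38 min, as a share of the substrate charged

The first reading of the amber run is about half of violet's, with half the substrate, so I take the rate as first order in substrate. Substrate is the limiting reagent in the blue run, with 750 mM against 900 mM of reagent.

The green run has twice violet's reagent. At equal time green has made more target, 64 mM against 40 mM, and so has lost more substrate, so I compare at equal target instead. Violet needs 9.47 min for what green holds at 5.4 min, which reads as an order in reagent of 0.811.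

The blue run has violet's ratio of reagent to substrate, 1.20. For a rate of this power form, two flasks with equal catalyst and equal ratio pass every share turned at times in one fixed proportion. I call that proportion the clock factor, the charge ratio raised to the order in reagent: 2.10 for blue over violet.

I correct violet's first mean rate for the slowing at half that target, which gives an opening rate of 8.31 mM min⁻¹. Blue then opens at 43.7 mM min⁻¹.

Blue reaches violet's last share, 56.3%, at 18.1 min. There the substrate slows the rate by a factor 0.437 and the reagent by 0.598, leaving 11.4 mM min⁻¹. At 75.0% turned the rate has fallen to 4.93 mM min⁻¹, and midway it is 7.89 mM min⁻¹. Stepping through these three rates, blue reaches 75.0% at 36.7 min, and by 38 min my reckoning stands at 75.9%.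

The forecast gives 0.7 for reagent, 0.95 for substrate, alike for the red comparison and 72% for blue. That last figure is lower than my reckoning, and its order in reagent is lower than mine. It holds back on blue with these words: “I shade this down slightly for possible substrate saturation”.

    catalyst + substrate ⇌ catalyst-substrate complex, settled at all times (0.5260 M⁻¹)
    catalyst + reagent ⇌ catalyst-reagent complex, settled at all times (6.860 M⁻¹)
    catalyst-substrate complex + catalyst-reagent complex → target + 2 catalyst (3816 M⁻¹ min⁻¹)
    substrate + reagent → target (0.06900 M⁻¹ min⁻¹)

The blue run gives 76.3%; the order in reagent round violet's charge is 0.85 and the order in substrate 1.0, and the red run against the violet run comes out alike. The clock factor 2.10 serves a second pair too. Green and amber also share one ratio of reagent to substrate, with charges twice apart, so the same order makes their clock factor 1.75. Target comes to half of the charge in the green run at 15.0 min and in the amber run at 27.2 min, a ratio of 1.81.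

(All runs come from a simulation with constants of no real substance.)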